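The formyl carbon, arene carbons C1 and C2 (benzaldehyde numbering: C3 OH, C4 OMe, C5 H, C6 OH), the benzylic CH2, the carbinol carbon and its oxygen outline a six-membered ring. The target is therefore treated as an opened 1-alkoxyisochroman and disconnected at the C1–CHO bond. The precursor is an (R)-1-aryltridecan-2-ol with both phenols benzylated and C1 and C5 unsubstituted. Its hydroxyl is loaded with an orthoformate carbon. Ionisation then closes the pyran ring and forges the aryl–carbon bond at C1 only, already at the aldehyde oxidation level. Dithiol ring opening, acetylation and two unmaskings complete the route.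

Key step: step 5

Assumption: (R)-epichlorohydrin of high enantiomeric purity and decylmagnesium bromide solution are taken as commercial; arene positions in all intermediates are quoted in the benzaldehyde numbering of the target; a numbered compound listed under Reactants is not repeated as a reagent.

Step 1
Reactants: 1 5-bromovanillin
Product: 3 2-bromo-6-methoxybenzene-1,4-diol, via aryl formate 2 (not isolated)
Conditions: 30% aq H2O2 (1.1 equiv), NaOH, H2O–THF, 0 °C → rt, N2; then 1 M HCl; crude product used at once
Reagents that add atoms: hydrogen peroxide, OO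
Why: Dakin oxidation: hydroperoxide adds to the aldehyde of the para-hydroxybenzaldehyde, the electron-rich aryl group migrates to oxygen, and the formate 2 is saponified in the same flask, while bromide and methyl ether are inert.

Step 2
Reactants: 3 2-bromo-6-methoxybenzene-1,4-diol
Product: 4 2,5-bis(benzyloxy)-1-bromo-3-methoxybenzene
Conditions: BnBr (2.5 equiv), K2CO3 (3 equiv), DMF, N2, rt → 60 °C
Reagents that add atoms: benzyl bromide, BrCc1ccccc1
Why: Williamson ether synthesis on both phenoxides; exclusion of air prevents quinone formation, and gentle heating carries the hydroxyl flanked by Br and OMe to completion.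

Step 3
Reactants: 5 (R)-epichlorohydrin; 6 decylmagnesium bromide
Product: 8 (2R)-2-undecyloxirane, via chlorohydrin 7 (not isolated)
Conditions: CuI (10 mol %), THF, −40 → 0 °C; 1 M HCl; then NaOH, MeOH–THF, 0 °C → rt
Reagents that add atoms: none
Why: Copper-catalysed Grignard opening of the epoxide at its unsubstituted carbon, followed by intramolecular Williamson closure onto the CH2Cl carbon; no bond to the stereocentre is touched and the priority order is unchanged, so (R)-5 gives (R)-8.

Step 4
Reactants: 4 2,5-bis(benzyloxy)-1-bromo-3-methoxybenzene; 8 (2R)-2-undecyloxirane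
Product: 10 (2R)-1-[2,5-bis(benzyloxy)-3-methoxyphenyl]tridecan-2-ol, via aryllithium 9 (not isolated)
Conditions: 4 (1.3 equiv), n-BuLi (1.25 equiv), THF, −78 °C; then 8 (1.0 equiv), BF3·OEt2 (1.3 equiv), −78 °C; H2O
Reagents that add atoms: none
Why: Bromine–lithium exchange followed by Lewis-acid-assisted SN2 opening of the terminal epoxide at its CH2 carbon; the C–O bond at the stereocentre persists, so the R configuration is transferred unchanged, and −78 °C keeps the ortho-benzyloxy aryllithium from proton transfer.

Step 5
Reactants: 10 (2R)-1-[2,5-bis(benzyloxy)-3-methoxyphenyl]tridecan-2-ol; 11 trimethyl orthoformate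
Product: 14 (3R)-5,8-bis(benzyloxy)-1,6-dimethoxy-3-undecyl-3,4-dihydro-1H-isochromene (both epimers at the acetal carbon), via mixed orthoester 12 (not isolated), via alkoxy(methoxy)carbenium ion 13 (not isolated)
Conditions: 11 (solvent), PPTS (2 mol %), 50 °C, MeOH distilled off; solid K2CO3, filter, evaporate; then TMSOTf (0.2 equiv), 4 Å MS, CH2Cl2 (0.01 M), −78 → −20 °C; Et3N
Reagents that add atoms: none
Why: This is an oxa-Pictet–Spengler cyclisation of a 2-arylethanol in its orthoformate variant: PPTS-catalysed alkoxy exchange hangs a dimethoxymethyl group on the carbinol oxygen (12), free 11 is evaporated, and TMSOTf then removes one methoxide to give the O-bound cation 13, which attacks arene carbon C1, after which proton loss from the arenium ion restores aromaticity and passes the acid on to the next molecule. The oxygen ring closes in a 6-endo-trig mode with respect to the C=O+ bond lying inside the tether, and the step makes both the carbinol O–C bond and the C1–C bond, so the future formyl carbon needs no redox adjustment afterwards. The selectivity needed is C1 against C5: C1 is para to the C4 methoxy group, ortho to the C6 benzyloxy group and closes a six-membered ring, whereas C5 is para to side-chain carbon C2 and cannot be spanned by a four-atom bridge, so only an untethered electrophile could reach it, and that is excluded by removing 11 before ionisation and by high dilution. The acetal carbon (C1 of the isochroman) is a new stereocentre governed only by an anomeric preference for axial methoxy, and both epimers are carried on because step 6 erases this centre, while isochroman C3 takes no part and stays R. The non-nucleophilic triflate counter-ion and the low temperature protect the benzyl ethers from dealkylation, above all the one next to the cationic carbon.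

Step 6
Reactants: 14 (3R)-5,8-bis(benzyloxy)-1,6-dimethoxy-3-undecyl-3,4-dihydro-1H-isochromene
Product: 16 (2R)-1-[2,5-bis(benzyloxy)-6-(1,3-dithian-2-yl)-3-methoxyphenyl]tridecan-2-yl acetate, via hydroxy dithiane 15 (not isolated)
Conditions: HS(CH2)3SH (1.2 equiv), BF3·OEt2 (0.3 equiv), CH2Cl2, −40 → 0 °C; then Et3N, Ac2O (4 equiv), DMAP (cat.), 0 °C → rt
Reagents that add atoms: propane-1,3-dithiol, SCCCS; acetic anhydride, CC(=O)OC(C)=O
Why: Transthioacetalisation followed by DMAP-catalysed acetylation: the Lewis acid ionises the benzylic acetal, the dithiol captures the cation twice and the second capture expels the ring oxygen, so the aldehyde carbon is locked as a 1,3-dithiane that cannot re-close onto the freed carbinol, which is then O-acetylated without touching any bond at the stereocentre.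

Step 7
Reactants: 16 (2R)-1-[2,5-bis(benzyloxy)-6-(1,3-dithian-2-yl)-3-methoxyphenyl]tridecan-2-yl acetate
Product: 17 (2R)-1-[2,5-bis(benzyloxy)-6-formyl-3-methoxyphenyl]tridecan-2-yl acetate
Conditions: MeI (10 equiv), CaCO3 (5 equiv), MeCN–H2O (9:1), 45 °C
Reagents that add atoms: water, O
Why: Alkylative dithiane hydrolysis: S-methylation makes sulfur a leaving group, the donor-rich arene stabilises the thionium ion and water supplies the carbonyl oxygen, while the non-oxidative buffered medium spares the acetate, the benzyl ethers and the oxidation-prone hydroquinone diether ring.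

Step 8
Reactants: 17 (2R)-1-[2,5-bis(benzyloxy)-6-formyl-3-methoxyphenyl]tridecan-2-yl acetate
Product: 18 (2R)-1-(2-formyl-3,6-dihydroxy-5-methoxyphenyl)tridecan-2-yl acetate (target)
Conditions: BCl3 (1 M in CH2Cl2, 4 equiv), pentamethylbenzene (6 equiv), CH2Cl2, −78 °C; MeOH–CHCl3, then H2O
Reagents that add atoms: none
Why: Lewis-acid cleavage of aryl benzyl ethers with a non-basic cation scavenger: at −78 °C only the O–benzyl bonds ionise and pentamethylbenzene intercepts the benzyl cations, so the C4 methyl ether, the secondary acetate and the aldehyde persist and the open C5 position is not C-benzylated.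

Compound list
1 | 5-bromovanillin (3-bromo-4-hydroxy-5-methoxybenzaldehyde) | COc1cc(C=O)cc(Br)c1O | starting material
2 | 3-bromo-4-hydroxy-5-methoxyphenyl formate | COc1cc(OC=O)cc(Br)c1O | intermediate
3 | 2-bromo-6-methoxybenzene-1,4-diol | COc1cc(O)cc(Br)c1O | intermediate
4 | 2,5-bis(benzyloxy)-1-bromo-3-methoxybenzene | COc1cc(OCc2ccccc2)cc(Br)c1OCc1ccccc1 | intermediate
5 | (R)-epichlorohydrin, (2R)-2-(chloromethyl)oxirane | ClC[C@H]1CO1 | starting material
6 | decylmagnesium bromide | CCCCCCCCCC[Mg]Br | starting material
7 | (2R)-1-chlorotridecan-2-ol | CCCCCCCCCCC[C@@H](O)CCl | intermediate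
8 | (2R)-2-undecyloxirane | CCCCCCCCCCC[C@@H]1CO1 | intermediate
9 | [2,5-bis(benzyloxy)-3-methoxyphenyl]lithium | [Li]c1cc(OCc2ccccc2)cc(OC)c1OCc1ccccc1 | intermediate
10 | (2R)-1-[2,5-bis(benzyloxy)-3-methoxyphenyl]tridecan-2-ol | CCCCCCCCCCC[C@H](Cc1cc(OCc2ccccc2)cc(OC)c1OCc1ccccc1)O | intermediate
11 | trimethyl orthoformate | COC(OC)OC | starting material
12 | (2R)-1-[2,5-bis(benzyloxy)-3-methoxyphenyl]-2-(dimethoxymethoxy)tridecane | CCCCCCCCCCC[C@H](Cc1cc(OCc2ccccc2)cc(OC)c1OCc1ccccc1)OC(OC)OC | intermediate
13 | {[(2R)-1-[2,5-bis(benzyloxy)-3-methoxyphenyl]tridecan-2-yl]oxy}(methoxy)carbenium triflate | CCCCCCCCCCC[C@H](Cc1cc(OCc2ccccc2)cc(OC)c1OCc1ccccc1)OC=[O+]C.[O-]S(=O)(=O)C(F)(F)F | intermediate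
14 | (3R)-5,8-bis(benzyloxy)-1,6-dimethoxy-3-undecyl-3,4-dihydro-1H-isochromene, epimers at C1 | CCCCCCCCCCC[C@@H]1Cc2c(OCc3ccccc3)c(OC)cc(OCc3ccccc3)c2C(OC)O1 | intermediate
15 | (2R)-1-[2,5-bis(benzyloxy)-6-(1,3-dithian-2-yl)-3-methoxyphenyl]tridecan-2-ol | CCCCCCCCCCC[C@H](Cc1c(C2SCCCS2)c(OCc2ccccc2)cc(OC)c1OCc1ccccc1)O | intermediate
16 | (2R)-1-[2,5-bis(benzyloxy)-6-(1,3-dithian-2-yl)-3-methoxyphenyl]tridecan-2-yl acetate | CCCCCCCCCCC[C@H](Cc1c(C2SCCCS2)c(OCc2ccccc2)cc(OC)c1OCc1ccccc1)OC(C)=O | intermediate
17 | (2R)-1-[2,5-bis(benzyloxy)-6-formyl-3-methoxyphenyl]tridecan-2-yl acetate | CCCCCCCCCCC[C@H](Cc1c(C=O)c(OCc2ccccc2)cc(OC)c1OCc1ccccc1)OC(C)=O | intermediate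
18 | (2R)-1-(2-formyl-3,6-dihydroxy-5-methoxyphenyl)tridecan-2-yl acetate | CCCCCCCCCCC[C@H](Cc1c(O)c(OC)cc(O)c1C=O)OC(C)=O | target

Total step count: 8. Longest linear sequence: 7 steps (1, 2, 4, 5, 6, 7, 8) from 5-bromovanillin.

Steps most likely to fail

Risk A, step 5. The doubly oxygen-stabilised cation may be too weak an electrophile. It could then be demethylated to the formate ester of the alcohol, or redistribute its alkoxy groups, faster than it attacks the ring. Extended acid contact may also strip the benzyl group next to the cationic carbon. The fallback sets out from 10 and returns at 14. It keeps the tether but takes the electrophile one oxidation level lower. Treating 10 with dimethoxymethane and BF3·OEt2 in CH2Cl2 at 0 °C is the standard formaldehyde-acetal oxa-Pictet–Spengler reaction. Through the far more electrophilic mono-oxocarbenium ion it should give (3R)-5,8-bis(benzyloxy)-6-methoxy-3-undecyl-3,4-dihydro-1H-isochromene F1. DDQ in CH2Cl2–MeOH then abstracts hydride from the O–CH2–aryl position, the only C–H bond that is both benzylic to the donor-rich ring and alpha to oxygen. Methanol traps the resulting cation to give 14. Simple aryl benzyl ethers are expected to tolerate DDQ under these conditions.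

Risk B, step 6. Expulsion of the ring oxygen may stall at the cyclic O,S-acetal stage. Alternatively, the thiol may dealkylate the benzyl ether conjugated with the cationic carbon, and the liberated phenol would then be acetylated. The fallback sets out from 14 and returns at 17, bypassing 16 and step 7. It masks the aldehyde without sulfur or Lewis acid. Heating 14 with 1,1-dimethylhydrazine and catalytic PPTS in EtOH should exchange both acetal oxygens for nitrogen. This gives the open, strongly conjugated (2R)-1-{2,5-bis(benzyloxy)-6-[(E)-(2,2-dimethylhydrazinylidene)methyl]-3-methoxyphenyl}tridecan-2-ol F2. Ac2O, pyridine and DMAP convert it into the corresponding tridecan-2-yl acetate F3. Biphasic hydrolysis with saturated aqueous oxalic acid and Et2O releases aldehyde 17, and the acetate is stable to this medium.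

Risk C, step 8. Boron bound to the freed C3 oxygen may chelate the neighbouring C4 methoxy group and cause demethylation. Acetate cleavage, or benzyl transfer to C5, may also intervene if scavenging is slow. The fallback sets out from 17 and returns at 18, and it makes no new compound (F0). The bond-breaking principle changes from Lewis-acid ionisation to heterogeneous hydrogenolysis: H2 (1 atm), Pd/C (10 wt % Pd on carbon), EtOAc, rt, stopped after uptake of two equivalents. No cation and no Lewis acid are involved. The aldehyde is deactivated toward reduction by the para methoxy group and by the hydrogen bond to the C6 hydroxyl, which forms as soon as that benzyl group is lost.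

Further compounds
F1 | step 5 | (3R)-5,8-bis(benzyloxy)-6-methoxy-3-undecyl-3,4-dihydro-1H-isochromene | CCCCCCCCCCC[C@@H]1Cc2c(OCc3ccccc3)c(OC)cc(OCc3ccccc3)c2CO1
F2 | step 6 | (2R)-1-{2,5-bis(benzyloxy)-6-[(E)-(2,2-dimethylhydrazinylidene)methyl]-3-methoxyphenyl}tridecan-2-ol | CCCCCCCCCCC[C@H](Cc1c(/C=N/N(C)C)c(OCc2ccccc2)cc(OC)c1OCc1ccccc1)O
F3 | step 6 | (2R)-1-{2,5-bis(benzyloxy)-6-[(E)-(2,2-dimethylhydrazinylidene)methyl]-3-methoxyphenyl}tridecan-2-yl acetate | CCCCCCCCCCC[C@H](Cc1c(/C=N/N(C)C)c(OCc2ccccc2)cc(OC)c1OCc1ccccc1)OC(C)=O
F0 | step 8 | none | none
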